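Remark: no connectivity error was found in the structures considered; the annulation product 8 is a keto–enol tautomer mixture and is written as its cyclohex-1-ene enol. The malonate alkyl group is treated as a protecting group and is benzyl here (not methyl), so that the ring-B acid can be freed without hydroxide. Dimethyl (1-diazo-2-oxopropyl)phosphonate and dibenzyl malonate are taken as stock reagents.

## Structural features

The target is a 3-pentylisocoumarin (ring A is the benzo ring; C1 lactone carbonyl, C3 pentyl, C6 hydroxyl) whose C8 oxygen forms a diaryl ether to C1' of ring B. Ring B is a 2,4-dihydroxy-6-pentylbenzoic acid (an olivetolic acid) in which only C3' still carries hydrogen. The target has no stereocentre; the only stereocentres of the plan are the two adjacent carbons C5 and C6 of cyclohexenone 8 (the future C1' and C6'), made together and erased on aromatisation. Fragile parts are the β-resorcylic acid of ring B (it loses CO2 under heat or strong acid, and its hindered esters resist saponification), the enol lactone (opened by hydroxide), and three electron-rich phenols that invite electrophilic halogenation or alkylation. The real difficulty is the diaryl ether: its oxygen lies between a hydroxyl and a pentyl group on ring B and next to C8a on ring A, so a late coupling of two hindered, electron-rich arenes is unattractive. A second difficulty is keeping the lactone carbonyl and the free acid on C5' apart at the end. The key step exploits that ring B, read as C5'(CO2R)–C6'(pentyl)–C1'(OAr)–C2'(O)–C3'–C4'(O), is the ring a malonate and a 3-en-2-one give by Michael–Claisen annulation, with C1' as the enone α-carbon. The ether C–O bond can therefore be made on an sp3 carbon from an unhindered phenol, and ring B is then built around it through C5'–C6' and C3'–C4'.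

## Logic of the disconnections

16 is traced to 15 by cutting four O–alkyl bonds (three O–CH3 and the ester O–CH2Ph). Cutting there frees the ring-B acid by alkyl–oxygen fission and not by hydroxide, which would open the lactone. The gain is that every protecting group falls in one operation. The forward step must stay cold enough not to decarboxylate 16 and must leave the diaryl ether and the enol lactone alone.

15 is cut at C4–C4a and O2–C3 into 11 and 13. In 11 only one position ortho to the carboxyl is free, so a carboxylate-directed C–H functionalisation has no regiochemical choice, and 13 brings C3, C4 and the pentyl chain at the right oxidation level. The pyranone and one side chain are removed at once. The forward step has to metalate a C–H bond beside a carboxyl flanked by a bulky aryloxy group, and the keto acid 14 must close in the same flask.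

13 is cut between the acyl carbon and the ylide carbon and goes back to 12. This is a routine acylation of a sulfur ylide; the demand is only that a second equivalent of ylide is present as base.

11 is cut at the C8a–C1 bond and goes back to 10. A halogen is an inert placeholder for the carboxyl through base, oxidant and alkylation, and it is turned into the acid by CO insertion. The forward step requires that the ring-B phenols are already capped; otherwise the C2' hydroxyl would trap the acyl–palladium as a seven-membered lactone. The hindered ester must survive aqueous carbonate.

10 goes back to 9 by cutting two O–CH3 bonds. The simplification is small but it buys compatibility with the two metal-catalysed steps; the forward alkylation must also reach the hydrogen-bonded hydroxyl next to the ester.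

9 goes back to 8 by formally adding H2 across C1' and C6'. The reduced ring is the one an annulation can deliver. The forward oxidation must remove hydrogen and not the aryloxy group, and must not halogenate either ring.

8 is cut at C5'–C6' and C3'–C4' into 5 and 6 (the key disconnection). Both bonds are polar and form in one flask, and ring B with all five substituents appears from an acyclic enone and a three-carbon diester. The forward step needs conjugate addition to an enone whose α-carbon carries a donor oxygen, followed by ring closure onto an ester.

5 is cut at its C=C bond (the future C6'–C1') into 3 and 4. A phosphonate fixes which α-carbon of the ketone becomes olefinic, so the methyl group cannot compete. The forward olefination must tolerate an enolisable aldehyde.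

3 is cut at the O–C(sp3) bond into 1 and 2. The ether is made before ring B exists, from an unhindered phenol and a carbene precursor. The forward step needs O–H insertion to beat any reaction at the arene or the bromide.

## Other disconnections considered

Alternative 1: The cut runs through ring A at C8–C8a and C4a–C5, so that ring A comes from a cyclohexadiene and an alkyne. In the forward sense the silyl dienol ether A1 of a 3-aryloxycyclohexenone would add across the ester-bearing triple bond of the diynoate A2. The bicyclo[2.2.2]octadiene would then shed ethene (Alder–Rickert) to give arene A3, with the C1 ester and the heptynyl group ortho to each other for a later 6-endo lactonisation.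
- In its favour: the polarisation of the 1,3-dioxygenated diene and of the ynoate agree, so all four substituents of ring A are placed in one step without a directing group. Neither carbon monoxide nor a C–H activation is needed. The C6 oxygen arrives as a silyl ether, which comes off far more gently than the ring-A methyl ether of the chosen plan. On these three points the alternative is the better one.
- Against it here: ring B must be supplied as a finished, fully substituted phenol (a 3-hydroxylated olivetolate), itself a multistep target. Its hydroxyl, flanked by pentyl and methoxy, must be joined to the cyclohexenone by addition–elimination, so the hindered ether is met head-on. A2 is not a stock compound and conjugated diynoates are heat-sensitive, while ethene extrusion usually asks for high temperature. The second triple bond may compete as dienophile, and the later closure must be steered 6-endo, not 5-exo. Ring B would also end as a hindered methyl ester beside the lactone.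
- Comparison: both plans rest on a dependable ring synthesis and both end with a global deprotection (equal). In step count the alternative is expected to be longer, because both partners need their own syntheses.

Alternative 2: The cut is C5–C6 of ring A, with ring A closed last onto a finished pyranone. In the forward sense a hindered amide base such as LiN(SiMe3)2 would deprotonate the 4-methyl group of pyranone A4. The vinylogous enolate would attack the acrylate ester carbonyl, expel methoxide, and the ketone would tautomerise to the C6 phenol of A5.
- In its favour: the step is redox-neutral and metal-free. The lactone, the pentyl chain and the free C6 hydroxyl are all in place once the ring closes, so only ring-B deprotection remains. This is the shortest tail of all the plans and better than the chosen one.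
- Against it here: A4 is elaborate, a 3-substituted 4-methyl-6-pentylpyran-2-one carrying a β-aryloxyacrylate with the ester cis to the pyranone. A β-aryloxyacrylate is a vinylogous carbonate, so the methoxide set free may add at the β-carbon and expel the ring-B phenoxide. The ether is thus exposed in the way the chosen plan avoids by placing oxygen α to the carbonyl. The first carbon of the pentyl chain is also vinylogously acidic, and pyranones are opened by nucleophiles. The same ready-made ring-B phenol as in alternative 1 is needed.
- Comparison: the alternative wins on the end-game and on leaving C6 unprotected. The chosen plan wins on accessibility of the precursor and on the security of the ether bond. Overall step count is expected to be no shorter, since the effort moves into A4.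

Alternative 3: The cut is C4'–C5' and C1'–C6' of ring B, which is made aromatic in one step around the same preformed ether. In the forward sense the 4-aryloxy Brassard diene A6 and methyl oct-2-ynoate A7 would combine in a [4+2] cycloaddition, and loss of methanol and of the silyl group would give benzoate A8.
- In its favour: this is the closest relative of the chosen plan. It starts from 1, and the ether is again made on an sp3 carbon (equal). Ring B arrives aromatic, so there is no oxidation step and no stereocentre is made and destroyed, and the C2' and C4' oxygens come out differentiated. On redox economy the alternative is better. The regiochemistry is polarity-matched (nucleophilic diene terminus to the β-carbon of the ynoate), which is equal to the chosen plan.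
- Against it here: a β-alkyl ynoate is a weak dienophile, the reacting diene terminus carries the bulky aryloxy group, and the C1'–C6' bond joins two substituted carbons. Forcing conditions are therefore likely, under which silyl ketene acetal dienes decompose or transfer silicon. The diene needs about three steps through a moisture-sensitive intermediate, and A8 carries the methyl ester that is hard to remove beside the lactone.
- Comparison: the number of operations from 1 to an aromatic ring-B bromide is about the same (equal), and everything downstream is identical. The chosen plan spends one extra oxidation but relies on a base-mediated annulation with a soft nucleophile and cheap reagents, not on a demanding cycloaddition.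

Key step: step 3

## Route

Step 1
Reactants: 1 2-bromo-5-methoxyphenol; 2 dimethyl (1-diazo-2-oxopropyl)phosphonate
Product: 3 dimethyl [1-(2-bromo-5-methoxyphenoxy)-2-oxopropyl]phosphonate (racemic)
Conditions: Rh2(OAc)4 (1 mol %), toluene, 80 °C, slow addition of 2
Reagents that add atoms: none
Why: Rhodium-carbenoid O–H insertion: 2 loses N2 at the dirhodium catalyst, the electrophilic carbenoid is taken by the phenol oxygen and a proton shift gives the α-aryloxy ketophosphonate; the doubly acceptor-substituted carbenoid is too stabilised for Wolff rearrangement or arene addition, and the new stereocentre is racemic and disappears in step 2.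

Step 2
Reactants: 3 dimethyl [1-(2-bromo-5-methoxyphenoxy)-2-oxopropyl]phosphonate; 4 hexanal
Product: 5 (Z)-3-(2-bromo-5-methoxyphenoxy)non-3-en-2-one
Conditions: NaH, THF, 0 °C; then 4, 0 °C to rt
Reagents that add atoms: none
Why: Horner–Wadsworth–Emmons olefination; the stabilised phosphonate anion adds to the aldehyde and loses dimethyl phosphate, which fixes the double bond at the aryloxy carbon with no competition from the methyl group. The (Z) isomer (pentyl trans to acetyl) is expected as the less strained one, and either isomer would serve in step 3.

Step 3
Reactants: 5 (Z)-3-(2-bromo-5-methoxyphenoxy)non-3-en-2-one; 6 dibenzyl malonate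
Product: 8 benzyl (5R*,6S*)-5-(2-bromo-5-methoxyphenoxy)-2-hydroxy-4-oxo-6-pentylcyclohex-1-ene-1-carboxylate (racemic trans; enol form), via Michael adduct 7 (not isolated)
Conditions: NaH (1.1 equiv), THF, 0 °C to reflux; then 1 M HCl, 0 °C
Reagents that add atoms: none
Why: Michael–Claisen (Michael–Dieckmann) annulation, the classical way from a 3-en-2-one and a malonate to a 6-alkylcyclohexane-1,3-dione carboxylate. The sodium malonate adds to C4 of 5 (the future C5'–C6' bond) to give 7; proton transfer then places the charge on the methyl ketone, whose enolate carbon attacks one ester carbonyl in a 6-exo-trig acyl substitution (the future C3'–C4' bond) and expels benzyloxide. The benzyloxide at once deprotonates the new β-diketone, and this irreversible last step pulls the reversible additions forward. No other closure is open, because the enolate at the aryloxy carbon of 7 could only form a four-membered ring. C6 is set in the conjugate addition without control (racemate), and C5, being α to the ketone, should equilibrate under base to the trans arrangement with both substituents equatorial; both centres vanish in step 4, so no control is needed. The step needs 1,4- over 1,2-addition, which the soft, reversibly adding malonate anion provides. It also needs the aryloxy group to stay: that oxygen sits on the α-carbon of the ketone and is never β to a carbanion, so there is no E1cB path to aryloxide. The aryl bromide and the methyl ether are inert to NaH in THF, and benzyloxide as the only alkoxide present cannot scramble the ester.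

Step 4
Reactants: 8 benzyl 5-(2-bromo-5-methoxyphenoxy)-2-hydroxy-4-oxo-6-pentylcyclohex-1-ene-1-carboxylate
Product: 9 benzyl 3-(2-bromo-5-methoxyphenoxy)-4,6-dihydroxy-2-pentylbenzoate
Conditions: I2 (20 mol %), DMSO, 80 °C
Reagents that add atoms: none
Why: Iodine-catalysed dehydrogenative aromatisation of a cyclohexane-1,3-dione to a resorcinol: enol iodination, loss of HI and tautomerisation give the arene, and DMSO reoxidises HI to iodine so that little free iodide or iodine is ever present. Both stereocentres are erased and the aryloxy group is kept because only hydrogen is removed from C5 and C6.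

Step 5
Reactants: 9 benzyl 3-(2-bromo-5-methoxyphenoxy)-4,6-dihydroxy-2-pentylbenzoate
Product: 10 benzyl 3-(2-bromo-5-methoxyphenoxy)-4,6-dimethoxy-2-pentylbenzoate
Conditions: MeI (excess), K2CO3, DMF, 50 °C
Reagents that add atoms: iodomethane, CI
Why: Williamson O-methylation of both phenols, the hydrogen-bonded one next to the ester reacting more slowly; capping stops the hydroxyl ortho to the ether from trapping the acyl–palladium of step 6 as a seven-membered lactone and keeps phenols out of the carbene chemistry of step 8.

Step 6
Reactants: 10 benzyl 3-(2-bromo-5-methoxyphenoxy)-4,6-dimethoxy-2-pentylbenzoate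
Product: 11 2-[3-(benzyloxycarbonyl)-4,6-dimethoxy-2-pentylphenoxy]-4-methoxybenzoic acid
Conditions: Pd(OAc)2 (5 mol %), xantphos (6 mol %), CO (1 atm), K2CO3, H2O, 1,4-dioxane, 95 °C; then aq. HCl
Reagents that add atoms: carbon monoxide, [C-]#[O+]; water, O
Why: Palladium-catalysed hydroxycarbonylation of an aryl bromide: zerovalent palladium inserts into C–Br, CO inserts and the acyl–palladium is taken by water or hydroxide. The benzyl benzoate, substituted at both ortho positions, is too hindered to be hydrolysed by carbonate.

Step 7
Reactants: 12 hexanoyl chloride
Product: 13 1-[dimethyl(oxo)-λ6-sulfanylidene]heptan-2-one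
Conditions: Me3S(O)I, KOtBu, THF, reflux; then 12, 0 °C to rt
Reagents that add atoms: trimethylsulfoxonium iodide, C[S+](C)(C)=O.[I-]
Why: Acylation of dimethylsulfoxonium methylide (the Corey–Chaykovsky ylide) by an acid chloride; a second equivalent of the methylide deprotonates the acylsulfoxonium salt to the stabilised β-keto ylide.

Step 8
Reactants: 11 2-[3-(benzyloxycarbonyl)-4,6-dimethoxy-2-pentylphenoxy]-4-methoxybenzoic acid; 13 1-[dimethyl(oxo)-λ6-sulfanylidene]heptan-2-one
Product: 15 benzyl 4,6-dimethoxy-3-[(6-methoxy-1-oxo-3-pentyl-1H-isochromen-8-yl)oxy]-2-pentylbenzoate, via keto acid 14 (not isolated)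
Conditions: [Cp*RhCl2]2 (4 mol %), AgSbF6 (16 mol %), NaOAc (0.5 equiv), (CF3)2CHOH, 80 °C
Reagents that add atoms: none
Why: Carboxylate-directed C–H acylmethylation with a sulfoxonium ylide as carbene source, followed by cyclodehydration. Trivalent rhodium forms a rhodacycle at the only free ortho C–H (the future C4a), the ylide loses DMSO to a rhodium carbene, and migratory insertion and protodemetalation give keto acid 14, whose carboxyl closes onto the ketone with loss of water. The sequence is redox-neutral, and a Friedel–Crafts closure to a xanthone is excluded because both positions of ring B ortho to the ether are substituted.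

Step 9
Reactants: 15 benzyl 4,6-dimethoxy-3-[(6-methoxy-1-oxo-3-pentyl-1H-isochromen-8-yl)oxy]-2-pentylbenzoate
Product: 16 4,6-dihydroxy-3-[(6-hydroxy-1-oxo-3-pentyl-1H-isochromen-8-yl)oxy]-2-pentylbenzoic acid
Conditions: BBr3 (8 equiv), CH2Cl2, −78 °C to rt; then ice-water
Reagents that add atoms: none
Why: Lewis-acid dealkylation of aryl methyl ethers and of a benzyl ester: boron binds each oxygen, bromide takes the methyl or benzyl carbon, and the boron aryloxides and acyloxyborane are hydrolysed on work-up. The diaryl ether and the enol lactone have no sp3 C–O bond and should survive, and the low temperature protects the β-resorcylic acid from decarboxylation.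

## Compound list

1 | 2-bromo-5-methoxyphenol | COc1ccc(Br)c(O)c1 | starting material
2 | dimethyl (1-diazo-2-oxopropyl)phosphonate | CC(=O)C(=[N+]=[N-])P(=O)(OC)OC | starting material
3 | dimethyl [1-(2-bromo-5-methoxyphenoxy)-2-oxopropyl]phosphonate (racemic) | CC(=O)C(Oc1cc(OC)ccc1Br)P(=O)(OC)OC | intermediate
4 | hexanal | CCCCCC=O | starting material
5 | (Z)-3-(2-bromo-5-methoxyphenoxy)non-3-en-2-one | CCCCC/C=C(\Oc1cc(OC)ccc1Br)C(C)=O | intermediate
6 | dibenzyl malonate (dibenzyl propanedioate) | O=C(CC(=O)OCc1ccccc1)OCc1ccccc1 | starting material
7 | dibenzyl 2-[3-(2-bromo-5-methoxyphenoxy)-2-oxononan-4-yl]propanedioate (racemic, mixture of diastereomers) | CCCCCC(C(Oc1cc(OC)ccc1Br)C(C)=O)C(C(=O)OCc1ccccc1)C(=O)OCc1ccccc1 | intermediate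
8 | benzyl (5R*,6S*)-5-(2-bromo-5-methoxyphenoxy)-2-hydroxy-4-oxo-6-pentylcyclohex-1-ene-1-carboxylate (racemic trans, one enantiomer drawn, enol form) | CCCCC[C@@H]1[C@@H](Oc2cc(OC)ccc2Br)C(=O)CC(O)=C1C(=O)OCc1ccccc1 | intermediate
9 | benzyl 3-(2-bromo-5-methoxyphenoxy)-4,6-dihydroxy-2-pentylbenzoate | CCCCCc1c(Oc2cc(OC)ccc2Br)c(O)cc(O)c1C(=O)OCc1ccccc1 | intermediate
10 | benzyl 3-(2-bromo-5-methoxyphenoxy)-4,6-dimethoxy-2-pentylbenzoate | CCCCCc1c(Oc2cc(OC)ccc2Br)c(OC)cc(OC)c1C(=O)OCc1ccccc1 | intermediate
11 | 2-[3-(benzyloxycarbonyl)-4,6-dimethoxy-2-pentylphenoxy]-4-methoxybenzoic acid | CCCCCc1c(Oc2cc(OC)ccc2C(=O)O)c(OC)cc(OC)c1C(=O)OCc1ccccc1 | intermediate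
12 | hexanoyl chloride | CCCCCC(=O)Cl | starting material
13 | 1-[dimethyl(oxo)-λ6-sulfanylidene]heptan-2-one | CCCCCC(=O)C=S(C)(C)=O | intermediate
14 | 2-[3-(benzyloxycarbonyl)-4,6-dimethoxy-2-pentylphenoxy]-4-methoxy-6-(2-oxoheptyl)benzoic acid | CCCCCC(=O)Cc1cc(OC)cc(Oc2c(OC)cc(OC)c(C(=O)OCc3ccccc3)c2CCCCC)c1C(=O)O | intermediate
15 | benzyl 4,6-dimethoxy-3-[(6-methoxy-1-oxo-3-pentyl-1H-isochromen-8-yl)oxy]-2-pentylbenzoate | CCCCCc1cc2cc(OC)cc(Oc3c(OC)cc(OC)c(C(=O)OCc4ccccc4)c3CCCCC)c2c(=O)o1 | intermediate
16 | 4,6-dihydroxy-3-[(6-hydroxy-1-oxo-3-pentyl-1H-isochromen-8-yl)oxy]-2-pentylbenzoic acid | CCCCCc1cc2cc(O)cc(Oc3c(O)cc(O)c(C(=O)O)c3CCCCC)c2c(=O)o1 | target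

## Step count and least certain steps

Total: 9 steps. Longest linear sequence: 8 steps (steps 1–6, 8 and 9); step 7 is a one-step side branch.

The key step, step 3, is most exposed to a slow conjugate addition. The α-aryloxy group donates into the double bond of 5, so deprotonation of 5 at its methyl group with self-condensation, or stalling at the open-chain stage, may outrun the annulation. The fallback activates the acceptor with a Lewis acid in place of activating the donor with base. From 6 (LiN(SiMe3)2, then Me3SiCl, THF, −78 °C) the silyl ketene acetal benzyl 3-(benzyloxy)-3-[(trimethylsilyl)oxy]prop-2-enoate F1 would be made and added to 5 under TiCl4 (CH2Cl2, −78 °C) in a Mukaiyama–Michael reaction. Aqueous work-up would give 7 as an isolated compound, which KOtBu in THF would close in a separate Dieckmann step, returning to the route at 8.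

In step 8 the carboxylate is a weak directing group and is twisted by the neighbouring aryloxy substituent, so C–H metalation may be slow while the ylide is consumed unproductively; the closure of the keto acid may also lag. The fallback sets out from 11. The acid would be converted (oxalyl chloride; then MeONH2·HCl, K2CO3) into the N-methoxyamide benzyl 4,6-dimethoxy-3-[5-methoxy-2-(methoxycarbamoyl)phenoxy]-2-pentylbenzoate F2. Its nitrogen-bound directing group holds trivalent rhodium more firmly. Coupling with 13 under [Cp*RhCl2]2/AgSbF6 with an acidic additive such as Zn(OTf)2 or pivalic acid, chosen so that the amide oxygen attacks the ketone and methoxyamine is lost, would return to the route at 15.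

In step 9 three things may go wrong. The electron-rich ring B may be alkylated by the benzyl bromide released. The boron-bound β-resorcylic acid may lose CO2 if warming is needed. The methyl ether flanked by the diaryl ether may be cleaved incompletely. The fallback separates the two kinds of cleavage and sets out from 15. Hydrogenolysis (H2, 1 atm, Pd/C, EtOAc, rt, short contact time to spare the pyranone double bond) would give 4,6-dimethoxy-3-[(6-methoxy-1-oxo-3-pentyl-1H-isochromen-8-yl)oxy]-2-pentylbenzoic acid F3 with no benzyl electrophile ever present. The three methyl ethers would then be removed with BCl3 and n-Bu4NI (CH2Cl2, −78 to 0 °C), where iodide is the soft nucleophile, returning to the route at 16.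

In step 4 the hot, mildly acidic medium may lead to loss of the aryloxy group by elimination of the phenol (which also gives an aromatic ring), to iodination of an electron-rich ring, or to attack of iodide at the benzyl ester. The fallback uses a non-halogen oxidation of a pre-formed diene and sets out from 8. Silylation (Me3SiCl, Et3N, CH2Cl2, 0 °C) would give benzyl (5R*,6S*)-5-(2-bromo-5-methoxyphenoxy)-6-pentyl-2,4-bis[(trimethylsilyl)oxy]cyclohexa-1,3-diene-1-carboxylate F4. DDQ at room temperature would dehydrogenate this cyclohexa-1,3-diene by hydride abstraction to benzyl 3-(2-bromo-5-methoxyphenoxy)-2-pentyl-4,6-bis[(trimethylsilyl)oxy]benzoate F5. Desilylation on mildly acidic work-up would return to the route at 9.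

In step 2 the phosphonate anion is stabilised by both acyl and phosphoryl groups and crowded by the aryloxy substituent, so addition may be slow enough for the aldehyde to enolise and self-condense; the preceding insertion could also be diverted by carbene attack on the arene. The fallback avoids the carbene and the phosphonate and sets out from 1. Alkylation with chloroacetone (K2CO3, KI, acetone, reflux) would give 1-(2-bromo-5-methoxyphenoxy)propan-2-one F6. An amine-catalysed aldol condensation with 4 at the oxygen-bearing methylene (pyrrolidine, AcOH, toluene, slow addition of 4) would return to the route at 5.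

## Further compounds

F1 | step 3 | benzyl 3-(benzyloxy)-3-[(trimethylsilyl)oxy]prop-2-enoate | C[Si](C)(C)OC(OCc1ccccc1)=CC(=O)OCc1ccccc1
F2 | step 8 | benzyl 4,6-dimethoxy-3-[5-methoxy-2-(methoxycarbamoyl)phenoxy]-2-pentylbenzoate | CCCCCc1c(Oc2cc(OC)ccc2C(=O)NOC)c(OC)cc(OC)c1C(=O)OCc1ccccc1
F3 | step 9 | 4,6-dimethoxy-3-[(6-methoxy-1-oxo-3-pentyl-1H-isochromen-8-yl)oxy]-2-pentylbenzoic acid | CCCCCc1cc2cc(OC)cc(Oc3c(OC)cc(OC)c(C(=O)O)c3CCCCC)c2c(=O)o1
F4 | step 4 | benzyl (5R*,6S*)-5-(2-bromo-5-methoxyphenoxy)-6-pentyl-2,4-bis[(trimethylsilyl)oxy]cyclohexa-1,3-diene-1-carboxylate (racemic trans, one enantiomer drawn) | CCCCC[C@@H]1[C@@H](Oc2cc(OC)ccc2Br)C(O[Si](C)(C)C)=CC(O[Si](C)(C)C)=C1C(=O)OCc1ccccc1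
F5 | step 4 | benzyl 3-(2-bromo-5-methoxyphenoxy)-2-pentyl-4,6-bis[(trimethylsilyl)oxy]benzoate | CCCCCc1c(Oc2cc(OC)ccc2Br)c(O[Si](C)(C)C)cc(O[Si](C)(C)C)c1C(=O)OCc1ccccc1
F6 | step 2 | 1-(2-bromo-5-methoxyphenoxy)propan-2-one | CC(=O)COc1cc(OC)ccc1Br
A1 | alternative 1 | methyl 3-{[3-(tert-butyldimethylsilyloxy)cyclohexa-1,3-dien-1-yl]oxy}-4,6-dimethoxy-2-pentylbenzoate | CCCCCc1c(OC2=CC(O[Si](C)(C)C(C)(C)C)=CCC2)c(OC)cc(OC)c1C(=O)OC
A2 | alternative 1 | methyl deca-2,4-diynoate | CCCCCC#CC#CC(=O)OC
A3 | alternative 1 | methyl 3-[5-(tert-butyldimethylsilyloxy)-3-(hept-1-yn-1-yl)-2-(methoxycarbonyl)phenoxy]-4,6-dimethoxy-2-pentylbenzoate | CCCCCC#Cc1cc(O[Si](C)(C)C(C)(C)C)cc(Oc2c(OC)cc(OC)c(C(=O)OC)c2CCCCC)c1C(=O)OC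
A4 | alternative 2 | methyl 3-{[(1E)-3-methoxy-1-(4-methyl-2-oxo-6-pentyl-2H-pyran-3-yl)-3-oxoprop-1-en-1-yl]oxy}-4,6-dimethoxy-2-pentylbenzoate | CCCCCc1cc(C)c(/C(Oc2c(OC)cc(OC)c(C(=O)OC)c2CCCCC)=C\C(=O)OC)c(=O)o1
A5 | alternative 2 | methyl 3-[(6-hydroxy-1-oxo-3-pentyl-1H-isochromen-8-yl)oxy]-4,6-dimethoxy-2-pentylbenzoate | CCCCCc1cc2cc(O)cc(Oc3c(OC)cc(OC)c(C(=O)OC)c3CCCCC)c2c(=O)o1
A6 | alternative 3 | {[4-(2-bromo-5-methoxyphenoxy)-1,3-dimethoxybuta-1,3-dien-1-yl]oxy}trimethylsilane (mixture of double-bond isomers) | COC(O[Si](C)(C)C)=CC(OC)=COc1cc(OC)ccc1Br
A7 | alternative 3 | methyl oct-2-ynoate | CCCCCC#CC(=O)OC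
A8 | alternative 3 | methyl 3-(2-bromo-5-methoxyphenoxy)-6-hydroxy-4-methoxy-2-pentylbenzoate | CCCCCc1c(Oc2cc(OC)ccc2Br)c(OC)cc(O)c1C(=O)OC
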